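Count chains first. I take each initiator to start one chain and the transfer agent to start none. Then one sum stays fixed through a run: unused initiator plus living chains plus dead chains equals the initiator charged. The earlier runs do not show this count, so it is my guess. The average length (the number-average degree of polymerisation) is monomer in chains over chains begun. If the charged initiator has begun its chains by the end, that is the fraction of the charge in chains divided by the loading. Set that fraction to one and you have the ceiling length, the units per chain if the whole charge of free monomer sits in chains: 19.6 for ash and oak alike. Length is ceiling times fraction in chains.

in all of them: initiator 5.1 mol%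
- summer: free monomer 1.3 mM (fed, over 2.0 min); transfer agent 0.20 mM; run made earlier
- dawn: free monomer 4 mM (fed, over 2.0 min); transfer agent 0.20 mM; run made earlier
- ash: free monomer 2.0 mM (fed, over 2.0 min); transfer agent 0.200 mM; time 5.0 min
- oak: free monomer 2.0 mM (fed, over 2.0 min); transfer agent 0.120 mM; time 5.0 min

| run | time / min | monomer in chains / % |
|---|---|---|
| summer | 0.250 | 3.9 |
| summer | 0.417 | 6.1 |
| summer | 0.833 | 14.7 |
| summer | 1.50 | 25.5 |
| summer | 3.00 | 35.7 |
| dawn | 0.667 | 21.0 |
| dawn | 1.33 | 46.2 |
| dawn | 2.00 | 70.1 |
| dawn | 2.50 | 84.0 |
| dawn | 3.00 | 90.2 |

(readings scatter by 0.5 percentage points)

1. which of the two ends with the longer chains by the average number of monomer units in a chain (chains begun, living or dead) ("neither" if they lie within 10%) (ash / oak / neither)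
2. average number of monomer units in a chain (chains begun, living or dead) at the end, ash
3. average number of monomer units in a chain (chains begun, living or dead) at the end, oak

- the average divides the monomer in chains by the number of chains begun, living and dead together
- the earlier runs do not show the number of chains; that part of a forecast is a guess
- percentages count the whole charge, also what has not yet gone in
- no earlier run changes the charge of transfer agent; that part of a forecast is a guess

You still need the fraction. Agent per initiator is 3.02 in summer and 0.980 in dawn. At 3.00 min, summer reads 35.7% and dawn 90.2%, so the run with more agent per initiator has less in chains. That reads as agent stopping chains. No run varies the agent charge, so the next step is a guess. Ash has 1.96, about midway, so I take the midpoint of the readings and get 12.3 units. Oak has 1.18, near dawn, so I take dawn's reading and get 17.7 units.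

The forecast says oak, with 12 for ash and 18 for oak, “Guessing that chains begun equal initiator only”.

The flasks give oak, with 11.0 for ash and 17.8 for oak.

    free monomer + initiator → living end + monomer in chains (k = 1100 M⁻¹ s⁻¹)
    free monomer + living end → monomer in chains + living end, rate k2*[living end]*[free monomer] (k = 460 M⁻¹ s⁻¹)
    living end + transfer agent → dead chain (kL = 160 M⁻¹ s⁻¹)

In ash, 99.3% of the initiation up to 5.0 min was done by 0.500 min; after that, living ends took up free monomer while transfer agent turned them into dead chains. At 5.00 min, 0.537% of the chains in ash still lived, fewer than the 10.4% in oak, with free monomer at 44.0% and 9.25%. The ceiling times the fraction in chains gives 11.0 for ash from 56.0%, and 17.8 for oak from 90.7%.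

Now take the flask like ash but with 2 mol% of initiator. Its ceiling is 50.0, higher than in ash, but its agent per initiator is 5.00, so you expect a fraction in chains under summer's. It holds 21.0% in chains at 5.00 min, and the length is 10.5, close to the 11.0 of ash.

All runs come from a simulation for substances that don't exist; scatter was added.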